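Remark on the chemistry: the single stereocentre (the carbinol carbon of the side chain) is read from the SMILES as S. The two ring oxygens of the deacetylated parent are equivalent, so it does not matter which of them finally carries the acetyl group.

## Structural features

- The target is one benzene ring with three substituents in a 1,3,5 array: C1 carries the CH2 terminus of a 2-hydroxytetradecyl chain, C3 a free phenolic OH and C5 an acetoxy group. C2, C4 and C6 carry hydrogen.
- The only stereocentre is the carbinol carbon C2' (S). It lies between the benzylic CH2 and the first CH2 of a linear dodecyl residue.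
- Both neighbours of that carbon are methylene groups, so an enantioselective reduction of the corresponding ketone has little to discriminate. The centre is better taken from a chiral three-carbon unit.
- In the deacetylated parent the two phenolic oxygens are exchanged by rotation about the aryl–CH2 bond. Acetylating one of them once the ring exists is therefore a statistical operation, and the free secondary alcohol competes as well.
- The aryl acetate is the fragile group. It is an activated ester that bases, nucleophiles and fluoride cleave or transfer, but it tolerates acid, so the end-game has to be acidic or neutral.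
- The real difficulty is not the skeleton. It is placing one acetyl group on one of two otherwise identical ring oxygens, beside an unprotected carbinol of defined configuration.

## Logic of the disconnections

In one sentence, the arene is made by benzannulation of 8 with 12; no aryl nucleophile and no resorcinol appear anywhere in the route.

**19 to 18.** The bonds cut are the aryl O–C(bridgehead) bond and the carbinol O–Si bond. Both are acid-labile, whereas the aryl acetate is stable to acid, so the last step can be run without base or fluoride. This masks both hydroxyls that must end up free while the acetate is in place. The forward step must intercept the bridgehead cation before it attacks the ring and must leave the ester alone.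

**18 to 17.** The bond cut is the acetyl C–O bond. In 17 the phenol is the only free hydroxyl, so the acetylation is exhaustive and not statistical. This removes the desymmetrisation problem from the end-game. It demands that 17 contain exactly one free ring oxygen, which the key step must supply.

**17 to 8 and 12 (key disconnection).** With the arene numbered C1 (OH), C3 (ether oxygen) and C5 (side chain), the ring bonds C1–C2 and C3–C4 are cut and the C2–C3 unit is excised as the two-carbon alkynyl ether 12. The remaining carbons C1, C4, C5 and C6 are the four-membered ring of 8. The oxygen on C1 is the ketone oxygen of 8 and the oxygen on C3 arrives with 12, so the two ring oxygens come from two reagents and emerge in different states (free OH and ether). The side chain is on C5 because it sits on C3 of 8. The gain is a 1,3,5-trisubstituted arene with differentiated oxygens from a cyclobutenone and an alkyne, with the stereocentre already in place. The forward step must be regioselective in the ketene–alkyne cycloaddition and must run under neutral thermal conditions.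

**12 to 9.** The bond cut is the O–C(sp) bond; the two alkyne carbons come from trichloroethylene. The bridgehead tertiary group is chosen because its aryl ether is acid-labile like a tert-butyl ether, yet its ynol ether cannot lose an alkene by a retro-ene reaction at the temperature of the key step. The forward step must add a hindered alkoxide and carry out a double elimination.

**8 to 7 to 6.** The cyclobutenone bonds C1–C2 and C3–C4 are cut (ketene–alkyne [2+2]), and the two C–Cl bonds of 7 are exchanged for C–H. The cycloaddition of a terminal alkyne places the ketene carbonyl carbon on the terminal alkyne carbon, which gives the 3-substituted cyclobutenone that the key step needs. The ring is thus reduced to a terminal alkyne. The silyl ether must survive zinc halide, and the dechlorination must spare the strained enone.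

**6 to 5 to 3 (through 4) to 1 and 2.** The bonds cut are the O–Si bond, the propargylic C2–C3 bond of 5 (acetylide plus epoxide 4) and the C3–C4 bond of the tetradecane chain (Grignard reagent 2 plus the epoxide of 1). The carbinol flanked by two methylenes is taken from a three-carbon chiral-pool unit whose two CH2 termini are attacked in turn by two carbon nucleophiles. The stereocentre itself never reacts. This brings the route down to commercial 1 and 2; each opening must occur at the unsubstituted carbon.

## Other disconnections considered

**Alternative 1:** Cut the aryl–CH2 bond (the first idea). Copper-catalysed opening of epoxide 4 by 3,5-dimethoxyphenylmagnesium bromide would give (2S)-1-(3,5-dimethoxyphenyl)tetradecan-2-ol A1. Exhaustive O-demethylation and acetylation of one ring oxygen would follow. This is the shortest route, but after demethylation the two phenols are identical by structure, so mono-acetylation can only be statistical and gives mixtures with unreacted and doubly acetylated material, with the secondary alcohol as a further competitor. A boron tribromide step is also needed. Moving the statistical step to the aryl bromide does not remove it. The chosen plan never passes through a symmetrical resorcinol.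

**Alternative 2:** A saturated ring aromatised late, copying the polyketide logic (a chain of 1,3-related carbonyls closed by Claisen condensation, as in the type 3 polyketide synthases that make alkylresorcinols). Michael–Claisen annulation of (3E,6S)-6-[(tert-butyldimethylsilyl)oxy]octadec-3-en-2-one A2 with dimethyl malonate, then decarboxylation, would give the dione 5-{(2S)-2-[(tert-butyldimethylsilyl)oxy]tetradecyl}cyclohexane-1,3-dione A3. Its mono enol acetate A4 would be dehydrogenated to the aryl acetate. The idea is attractive because a 1,3-dione can be O-acetylated only once. It is set aside for three reasons: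
- A4 is a vinylogous anhydride, an acyl donor. The known dehydrogenations (halogenation–elimination, palladium-catalysed aerobic oxidation, quinone oxidants) all pass through enols or enolates in acidic or basic media and are expected to transfer or hydrolyse the acetyl group.
- The alkoxide conditions of the annulation invite E1cB loss of the silyloxy group from A2.
- A2 itself needs an asymmetric β-keto ester hydrogenation and several further steps, so the route is longer.

**Alternative 3:** One aromatic ring made from another, by opening and re-closing a pyrylium ring. Lateral aldol addition of lithiated 2,6-dimethyl-4H-pyran-4-one to tridecanal would give the whole C20 skeleton in one step as racemic 2-(2-hydroxytetradecyl)-6-methyl-4H-pyran-4-one A5. Silylation and O-methylation would give the 4-methoxypyrylium triflate A6. Hydroxide would open it to a 1,5-dicarbonyl compound that re-closes by aldol condensation to 3-{2-[(tert-butyldimethylsilyl)oxy]tetradecyl}-5-methoxyphenol A7, with differentiated oxygens. It is set aside for four reasons: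
- The opened intermediate can close through either the methyl carbon or the side-chain methylene, so constitutional isomers are expected.
- The β-silyloxy ketone formed on ring opening is prone to elimination in hydroxide.
- A5 is racemic, and its ketone is flanked by two methylenes, so no reliable enantioselective reduction is in sight.
- The methyl ether of A7 cannot be cleaved beside an aryl acetate.

Key step: step 7

## Route

Step 1
Reactants: 1 (S)-epichlorohydrin; 2 undecylmagnesium bromide
Product: 3 (2S)-1-chlorotetradecan-2-ol
Conditions: CuI (10 mol%), THF, −40 → −20 °C; then H2O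
Reagents that add atoms: none
Why: Copper-catalysed Grignard opening of a terminal epoxide (SN2 at the unsubstituted ring carbon); the stereocentre is not a reacting centre, so its configuration is retained, and the descriptor stays S because CH2Cl still outranks the alkyl branch. Low temperature and the soft organocopper nucleophile favour epoxide opening over displacement of chloride.

Step 2
Reactants: 3 (2S)-1-chlorotetradecan-2-ol
Product: 5 (4S)-hexadec-1-yn-4-ol, via (S)-1,2-epoxytetradecane 4 (not isolated)
Conditions: LiC≡CH·H2NCH2CH2NH2 (3.5 equiv), DMSO, 0 °C → rt; then H2O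
Reagents that add atoms: lithium acetylide–ethylenediamine complex, [Li]C#C.NCCN
Why: The first equivalent of base forms the alkoxide, which closes epoxide 4 by intramolecular Williamson displacement of chloride; acetylide then opens 4 at its terminal carbon (SN2). The carbinol carbon is never attacked, so the S configuration is retained (CH2–C≡CH outranks the alkyl chain just as CH2Cl did).

Step 3
Reactants: 5 (4S)-hexadec-1-yn-4-ol
Product: 6 tert-butyl{[(4S)-hexadec-1-yn-4-yl]oxy}dimethylsilane
Conditions: TBSCl, imidazole, DMF, rt
Reagents that add atoms: tert-butyldimethylsilyl chloride (TBSCl), CC(C)(C)[Si](C)(C)Cl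
Why: Standard imidazole-mediated silylation of a secondary alcohol; the silyl ether masks the only hydroxyl through the acylating, reducing and thermal steps that follow and is acid-labile at the end.

Step 4
Reactants: 6 tert-butyl{[(4S)-hexadec-1-yn-4-yl]oxy}dimethylsilane
Product: 7 4,4-dichloro-3-{(2S)-2-[(tert-butyldimethylsilyl)oxy]tetradecyl}cyclobut-2-en-1-one
Conditions: Cl3CCOCl (2 equiv), zinc–copper couple (3 equiv), DME (2 equiv), Et2O, rt, slow addition
Reagents that add atoms: dichloroketene, O=C=C(Cl)Cl, generated in the flask from trichloroacetyl chloride, O=C(Cl)C(Cl)(Cl)Cl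
Why: Staudinger-type ketene–alkyne [2+2] cycloaddition; the carbonyl carbon of the reductively generated dichloroketene bonds to the terminal alkyne carbon, so the side chain ends up on C3 of the cyclobutenone. DME ties up ZnCl2 and so protects the silyl ether; a shift of chlorine within the ring would be harmless because reduction converges on the same product.

Step 5
Reactants: 7 4,4-dichloro-3-{(2S)-2-[(tert-butyldimethylsilyl)oxy]tetradecyl}cyclobut-2-en-1-one
Product: 8 3-{(2S)-2-[(tert-butyldimethylsilyl)oxy]tetradecyl}cyclobut-2-en-1-one
Conditions: Zn dust, AcOH, TMEDA, EtOH, 0 °C → rt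
Reagents that add atoms: none
Why: Zinc reduction of an α,α-dichloroketone (two successive C–Cl reductions through zinc enolates that are protonated by acetic acid); the amine-buffered medium is mild enough to leave the strained enone and the silyl ether untouched.

Step 6
Reactants: 9 adamantan-1-ol
Product: 12 1-(ethynyloxy)adamantane, via dichlorovinyl ether 10 (not isolated), via lithium alkoxyacetylide 11 (not isolated)
Conditions: KH, THF, 0 °C → rt; Cl2C=CHCl, rt; n-BuLi (2.5 equiv), −78 → −40 °C; MeOH, −78 °C
Reagents that add atoms: trichloroethylene, ClC=C(Cl)Cl
Why: The trichloroethylene route to alkynyl ethers: the alkoxide dehydrochlorinates trichloroethylene to dichloroacetylene and adds to it to give 10, and n-BuLi then effects elimination and chlorine–lithium exchange to acetylide 11, which methanol protonates. Unlike a tert-butyl ynol ether, 12 cannot decompose by retro-ene loss of an alkene, because that would require a bridgehead double bond.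

Step 7
Reactants: 8 3-{(2S)-2-[(tert-butyldimethylsilyl)oxy]tetradecyl}cyclobut-2-en-1-one; 12 1-(ethynyloxy)adamantane
Product: 17 3-(adamantan-1-yloxy)-5-{(2S)-2-[(tert-butyldimethylsilyl)oxy]tetradecyl}phenol, via vinylketene 13 (not isolated), via 4-alkenylcyclobutenone 14 (not isolated), via dienylketene 15 (not isolated), via cyclohexa-2,4-dienone 16 (not isolated)
Conditions: 12 (2 equiv), toluene (0.2 M), 80 °C, then 110 °C
Reagents that add atoms: none
Why: Danheiser benzannulation, the closest known reaction type being the thermal annulation of 3-alkylcyclobutenones with alkoxyacetylenes. Heating opens 8 by a reversible 4π electrocyclic reaction to vinylketene 13, whose ketene C=C bond adds to the electron-rich alkyne 12 in a [2+2] cycloaddition that closes the transient four-membered ring of 14. The regiochemistry of this cycloaddition is fixed by polarisation: the nucleophilic terminal carbon of the ynol ether attacks the electrophilic ketene carbonyl carbon, so the ether oxygen ends up β to the carbonyl, and this places OH and the ether oxygen 1,3 on the arene and the side chain (on C3 of 8) at C5. A second 4π opening of 14 gives dienylketene 15, and the six-membered carbocycle, the only ring that remains, is closed by a thermally allowed disrotatory 6π electrocyclisation of 15 (bond between the ketene carbon and the terminal methylene) to dienone 16, which tautomerises irreversibly to phenol 17. No new stereocentre survives (the ring stereocentre of 14 is destroyed on opening), and the existing carbinol centre is separated from the π-system by a methylene group in a neutral aprotic medium, so its S configuration is untouched. Beyond regiochemistry the step needs chemoselectivity against acylation of the product phenol by 13, which an excess of 12 and moderate dilution secure by keeping the stationary concentration of 13 low. The bridgehead ether of 12 has no retro-ene path, so 12 should tolerate 110 °C. The two ring oxygens of 17 come from two different reagents and emerge in different states, one free and one etherified, which is the desymmetrisation that the target demands.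

Step 8
Reactants: 17 3-(adamantan-1-yloxy)-5-{(2S)-2-[(tert-butyldimethylsilyl)oxy]tetradecyl}phenol
Product: 18 3-(adamantan-1-yloxy)-5-{(2S)-2-[(tert-butyldimethylsilyl)oxy]tetradecyl}phenyl acetate
Conditions: Ac2O (1.5 equiv), pyridine, DMAP (cat.), CH2Cl2, 0 °C → rt
Reagents that add atoms: acetic anhydride, CC(=O)OC(C)=O
Why: DMAP-catalysed acylation; the phenol is the only free hydroxyl in 17, so the acetylation can be driven to completion and is not statistical.

Step 9
Reactants: 18 3-(adamantan-1-yloxy)-5-{(2S)-2-[(tert-butyldimethylsilyl)oxy]tetradecyl}phenyl acetate
Product: 19 3-hydroxy-5-[(2S)-2-hydroxytetradecyl]phenyl acetate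
Conditions: TFA–CH2Cl2 (1:1), Et3SiH (10 equiv), H2O (5 equiv), 0 °C → rt; then pH 7 buffer–MeOH, rt, brief
Reagents that add atoms: none
Why: SN1 acidolysis of a tertiary alkyl aryl ether together with acid hydrolysis of the silyl ether; Et3SiH reduces the bridgehead cation (ionic hydrogenation) and, being the better and far more concentrated nucleophile, should outcompete attack on the ring. Aryl acetates are stable to trifluoroacetic acid at room temperature, and the neutral methanolic buffer cleaves any trifluoroacetate formed at the carbinol, whose carbon is never ionised, so the S configuration is kept.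

## Compound list

1 | (S)-epichlorohydrin, (2S)-2-(chloromethyl)oxirane | ClC[C@@H]1CO1 | starting material
2 | undecylmagnesium bromide | CCCCCCCCCCC[Mg]Br | starting material
3 | (2S)-1-chlorotetradecan-2-ol | ClC[C@@H](O)CCCCCCCCCCCC | intermediate
4 | (S)-1,2-epoxytetradecane, (2S)-2-dodecyloxirane | CCCCCCCCCCCC[C@H]1CO1 | intermediate
5 | (4S)-hexadec-1-yn-4-ol | C#CC[C@@H](O)CCCCCCCCCCCC | intermediate
6 | tert-butyl{[(4S)-hexadec-1-yn-4-yl]oxy}dimethylsilane | C#CC[C@@H](O[Si](C)(C)C(C)(C)C)CCCCCCCCCCCC | intermediate
7 | 4,4-dichloro-3-{(2S)-2-[(tert-butyldimethylsilyl)oxy]tetradecyl}cyclobut-2-en-1-one | O=C1C=C(C[C@@H](O[Si](C)(C)C(C)(C)C)CCCCCCCCCCCC)C1(Cl)Cl | intermediate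
8 | 3-{(2S)-2-[(tert-butyldimethylsilyl)oxy]tetradecyl}cyclobut-2-en-1-one | O=C1C=C(C[C@@H](O[Si](C)(C)C(C)(C)C)CCCCCCCCCCCC)C1 | intermediate
9 | adamantan-1-ol | OC12CC3CC(CC(C3)C1)C2 | starting material
10 | 1-{[(E)-1,2-dichloroethenyl]oxy}adamantane | Cl/C=C(/Cl)OC12CC3CC(CC(C3)C1)C2 | intermediate
11 | lithium 2-(adamantan-1-yloxy)ethynide | [Li]C#COC12CC3CC(CC(C3)C1)C2 | intermediate
12 | 1-(ethynyloxy)adamantane | C#COC12CC3CC(CC(C3)C1)C2 | intermediate
13 | (5S)-5-[(tert-butyldimethylsilyl)oxy]-3-methylideneheptadec-1-en-1-one (vinylketene) | O=C=CC(=C)C[C@@H](O[Si](C)(C)C(C)(C)C)CCCCCCCCCCCC | intermediate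
14 | 3-(adamantan-1-yloxy)-4-{(4S)-4-[(tert-butyldimethylsilyl)oxy]hexadec-1-en-2-yl}cyclobut-2-en-1-one (both epimers at ring C4) | O=C1C=C(OC23CC4CC(CC(C4)C2)C3)C1C(=C)C[C@@H](O[Si](C)(C)C(C)(C)C)CCCCCCCCCCCC | intermediate
15 | (3E,7S)-3-(adamantan-1-yloxy)-7-[(tert-butyldimethylsilyl)oxy]-5-methylidenenonadeca-1,3-dien-1-one (dienylketene, ketenyl and alkenyl groups cis) | O=C=C/C(OC12CC3CC(CC(C3)C1)C2)=C\C(=C)C[C@@H](O[Si](C)(C)C(C)(C)C)CCCCCCCCCCCC | intermediate
16 | 3-(adamantan-1-yloxy)-5-{(2S)-2-[(tert-butyldimethylsilyl)oxy]tetradecyl}cyclohexa-2,4-dien-1-one | O=C1C=C(OC23CC4CC(CC(C4)C2)C3)C=C(C[C@@H](O[Si](C)(C)C(C)(C)C)CCCCCCCCCCCC)C1 | intermediate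
17 | 3-(adamantan-1-yloxy)-5-{(2S)-2-[(tert-butyldimethylsilyl)oxy]tetradecyl}phenol | Oc1cc(OC23CC4CC(CC(C4)C2)C3)cc(C[C@@H](O[Si](C)(C)C(C)(C)C)CCCCCCCCCCCC)c1 | intermediate
18 | 3-(adamantan-1-yloxy)-5-{(2S)-2-[(tert-butyldimethylsilyl)oxy]tetradecyl}phenyl acetate | CC(=O)Oc1cc(OC23CC4CC(CC(C4)C2)C3)cc(C[C@@H](O[Si](C)(C)C(C)(C)C)CCCCCCCCCCCC)c1 | intermediate
19 | 3-hydroxy-5-[(2S)-2-hydroxytetradecyl]phenyl acetate | CCCCCCCCCCCC[C@H](O)Cc1cc(O)cc(OC(C)=O)c1 | target

## Step count and least certain steps

Total step count: 9. Longest linear sequence: 8 steps (steps 1–5 and 7–9, from 1), with step 6 as a one-step branch from 9.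

**Step 7 (key step).** The most likely failures are acylation of the newly formed phenol by the vinylketene, thermal oligomerisation of the terminal ynol ether before it is captured, and stalling at the vinylcyclobutenone stage if the second ring opening is slow. All three follow from running a bimolecular capture of a reactive ketene at 80–110 °C.
Fallback (sets out from 3, returns at 19; gives up the built-in differentiation and accepts one statistical step):
- 3 is closed with aqueous NaOH to epoxide 4, which is isolated.
- [3,5-Bis(benzyloxy)phenyl]magnesium bromide F1 is made from commercial 1,3-bis(benzyloxy)-5-bromobenzene and magnesium. It opens 4 under CuI catalysis to (2S)-1-[3,5-bis(benzyloxy)phenyl]tetradecan-2-ol F2.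
- Hydrogenolysis (H2, Pd/C) gives 5-[(2S)-2-hydroxytetradecyl]benzene-1,3-diol F3.
- One equivalent of Ac2O in cold aqueous NaOH acetylates a phenoxide in preference to the alcohol and gives 19 after separation from unreacted and doubly acetylated material.

**Step 9.** The risks are C-alkylation of the activated ring by the bridgehead cation (including collapse within the ion pair before the silane intervenes), slow ionisation of the bridgehead ether, and trifluoroacetylation of the carbinol, whose removal must not cost the aryl acetate.
Fallback (sets out from 17, returns at 19; relays the differentiation through a benzyl group so that the acid step is run before any ester is present):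
- 17 is benzylated (BnBr, K2CO3, DMF) to 1-{3-(benzyloxy)-5-[(2S)-2-(tert-butyldimethylsilyloxy)tetradecyl]phenoxy}adamantane F4.
- Acidolysis (TFA, Et3SiH, thioanisole, then K2CO3–MeOH) gives 3-(benzyloxy)-5-[(2S)-2-hydroxytetradecyl]phenol F5. With no ester in the molecule, forcing scavenger-rich conditions and a basic work-up can be used freely.
- Phenoxide-selective acetylation (Ac2O, aqueous NaOH, 0 °C) gives 3-(benzyloxy)-5-[(2S)-2-hydroxytetradecyl]phenyl acetate F6.
- Neutral hydrogenolysis (H2, Pd/C, EtOAc) gives 19.

**Step 4.** The risks are Lewis-acid cleavage of the silyl ether by zinc chloride and oligomerisation of dichloroketene in competition with a sluggish unactivated alkyne.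
Fallback (sets out from 6, returns at 8; a keteniminium [2+2] cycloaddition that avoids zinc halide and makes the dechlorination unnecessary):
- N,N-Dimethylacetamide, Tf2O and 2,4,6-collidine in 1,2-dichloroethane at reflux generate the keteniminium triflate, which adds to the alkyne of 6 to give N-{3-[(2S)-2-(tert-butyldimethylsilyloxy)tetradecyl]cyclobut-2-en-1-ylidene}-N-methylmethanaminium triflate F7.
- Aqueous NaHCO3 hydrolyses F7 directly to 8.

**Step 6.** The risks are incomplete addition of the hindered bridgehead alkoxide to the dichloroacetylene generated in the flask and over-metalation during the elimination.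
Fallback (sets out from 9, returns at 12; a formate olefination route):
- 9 is formylated (acetic formic anhydride, pyridine) to adamantan-1-yl formate F8.
- Dibromo-olefination (CBr4, PPh3, CH2Cl2) gives 1-[(2,2-dibromoethenyl)oxy]adamantane F9.
- n-BuLi (2 equiv, −78 °C) effects elimination and bromine–lithium exchange in the Corey–Fuchs manner, and methanol then gives 12.

Further compounds

F1 | step 7 | [3,5-bis(benzyloxy)phenyl]magnesium bromide | Br[Mg]c1cc(OCc2ccccc2)cc(OCc2ccccc2)c1
F2 | step 7 | (2S)-1-[3,5-bis(benzyloxy)phenyl]tetradecan-2-ol | CCCCCCCCCCCC[C@H](O)Cc1cc(OCc2ccccc2)cc(OCc2ccccc2)c1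
F3 | step 7 | 5-[(2S)-2-hydroxytetradecyl]benzene-1,3-diol | CCCCCCCCCCCC[C@H](O)Cc1cc(O)cc(O)c1
F4 | step 9 | 1-{3-(benzyloxy)-5-[(2S)-2-(tert-butyldimethylsilyloxy)tetradecyl]phenoxy}adamantane | CCCCCCCCCCCC[C@H](O[Si](C)(C)C(C)(C)C)Cc1cc(OCc2ccccc2)cc(OC23CC4CC(CC(C4)C2)C3)c1
F5 | step 9 | 3-(benzyloxy)-5-[(2S)-2-hydroxytetradecyl]phenol | CCCCCCCCCCCC[C@H](O)Cc1cc(O)cc(OCc2ccccc2)c1
F6 | step 9 | 3-(benzyloxy)-5-[(2S)-2-hydroxytetradecyl]phenyl acetate | CCCCCCCCCCCC[C@H](O)Cc1cc(OC(C)=O)cc(OCc2ccccc2)c1
F7 | step 4 | N-{3-[(2S)-2-(tert-butyldimethylsilyloxy)tetradecyl]cyclobut-2-en-1-ylidene}-N-methylmethanaminium triflate | C[N+](C)=C1C=C(C[C@@H](O[Si](C)(C)C(C)(C)C)CCCCCCCCCCCC)C1.[O-]S(=O)(=O)C(F)(F)F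
F8 | step 6 | adamantan-1-yl formate | O=COC12CC3CC(CC(C3)C1)C2
F9 | step 6 | 1-[(2,2-dibromoethenyl)oxy]adamantane | BrC(Br)=COC12CC3CC(CC(C3)C1)C2
A1 | alternative 1 | (2S)-1-(3,5-dimethoxyphenyl)tetradecan-2-ol | CCCCCCCCCCCC[C@H](O)Cc1cc(OC)cc(OC)c1
A2 | alternative 2 | (3E,6S)-6-[(tert-butyldimethylsilyl)oxy]octadec-3-en-2-one | CCCCCCCCCCCC[C@H](O[Si](C)(C)C(C)(C)C)C/C=C/C(C)=O
A3 | alternative 2 | 5-{(2S)-2-[(tert-butyldimethylsilyl)oxy]tetradecyl}cyclohexane-1,3-dione | CCCCCCCCCCCC[C@H](O[Si](C)(C)C(C)(C)C)CC1CC(=O)CC(=O)C1
A4 | alternative 2 | 5-{(2S)-2-[(tert-butyldimethylsilyl)oxy]tetradecyl}-3-oxocyclohex-1-en-1-yl acetate (both epimers at ring C5) | CCCCCCCCCCCC[C@H](O[Si](C)(C)C(C)(C)C)CC1CC(=O)C=C(OC(C)=O)C1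
A5 | alternative 3 | 2-(2-hydroxytetradecyl)-6-methyl-4H-pyran-4-one (racemic) | CCCCCCCCCCCCC(O)CC1=CC(=O)C=C(C)O1
A6 | alternative 3 | 2-{2-[(tert-butyldimethylsilyl)oxy]tetradecyl}-4-methoxy-6-methylpyrylium triflate (racemic) | CCCCCCCCCCCCC(O[Si](C)(C)C(C)(C)C)Cc1cc(OC)cc(C)[o+]1.[O-]S(=O)(=O)C(F)(F)F
A7 | alternative 3 | 3-{2-[(tert-butyldimethylsilyl)oxy]tetradecyl}-5-methoxyphenol (racemic) | CCCCCCCCCCCCC(O[Si](C)(C)C(C)(C)C)Cc1cc(O)cc(OC)c1
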